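**Retrosynthetic overview**
- Building blocks: 4-allyl-2,6-dimethoxyphenol 1, isomerised to the E-propenyl phenol 2 and O-vinylated to aryl vinyl ether 3, plus 3,4,5-trimethoxybenzaldehyde 4.
- Key disconnection: an acyl anion equivalent (Breslow enaminol 5, from 4 and a chiral triazolylidene) adds to vinyl ether 3, which acts as a latent 1-aryloxyethyl cation. This joins two normally electrophilic carbons, forms the C(=O)–CH(OAr) bond of target 6 and sets its only stereocentre in the same step.
- Supporting disconnections: the aryl O–vinyl bond of 3 (transfer vinylation of 2) and the allyl to (E)-propenyl isomerisation of 1.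
- Rings: none are formed; both benzene rings are bought intact.

Assumption: by CIP analysis the given SMILES is the (S)-enantiomer with an E-propenyl group; isomerically pure (E)-2,6-dimethoxy-4-propenylphenol is taken not to be a cheap catalogue item, so it is made from cheap 4-allyl-2,6-dimethoxyphenol (if it is bought pure, step 1 drops out).

**Step 1**
Reactants: 1 4-allyl-2,6-dimethoxyphenol (methoxyeugenol)
Product: 2 (E)-2,6-dimethoxy-4-(prop-1-en-1-yl)phenol
Conditions: RuHCl(CO)(PPh3)3 (2 mol%), toluene, 90 °C; residual Z isomer removed on AgNO3–SiO2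
Reagents that add atoms: none
Why: Ru–hydride alkene isomerisation (hydrometalation/β-hydride elimination) moves the terminal double bond into conjugation with the arene under thermodynamic control, which gives the E-propenyl isomer (about 95:5 or better) and tolerates the free phenol.

**Step 2**
Reactants: 2 (E)-2,6-dimethoxy-4-(prop-1-en-1-yl)phenol
Product: 3 (E)-1,3-dimethoxy-5-(prop-1-en-1-yl)-2-(vinyloxy)benzene
Conditions: vinyl acetate (2 equiv), [Ir(cod)Cl]2 (1 mol%), Na2CO3 (1.0 equiv), toluene, 100 °C
Reagents that add atoms: vinyl acetate, C=COC(C)=O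
Why: Ir-catalysed transfer vinylation of a phenol (addition of the phenoxide to Ir-bound vinyl acetate, then β-acetoxy elimination) gives the aryl vinyl ether directly; the conjugated E-propenyl group and the methyl ethers are inert to carbonate at 100 °C.

**Step 3**
Reactants: 3 (E)-1,3-dimethoxy-5-(prop-1-en-1-yl)-2-(vinyloxy)benzene; 4 3,4,5-trimethoxybenzaldehyde
Product: 6 (S,E)-2-[2,6-dimethoxy-4-(prop-1-en-1-yl)phenoxy]-1-(3,4,5-trimethoxyphenyl)propan-1-one, via Breslow enaminol 5 (not isolated)
Conditions: 4 (1.0 equiv), 3 (2.0 equiv), (S)-5-benzyl-2-mesityl-6,7-dihydro-5H-pyrrolo[2,1-c][1,2,4]triazol-2-ium BF4 (15 mol%), K3PO4 (15 mol%), 1,4-dioxane, 4 Å MS, 70 °C, Ar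
Reagents that add atoms: none
Why: Proposed new method: the triazolylidene turns 4 into Breslow enaminol 5, an acyl anion equivalent, which should add to the electron-rich vinyl ether 3 in a concerted but asynchronous Conia-ene-type hydroacylation (enol O–H to the nucleophilic CH2 terminus, enaminol carbon to the incipient oxocarbenium carbon), so the acyl group ends on the O-bearing carbon and the benzyl-shielded catalyst selects the enantiotopic face of the vinyl ether, setting the new stereocentre as S (the sense of induction cannot be predicted with confidence, so it is checked in a test run and the (R)-catalyst is used if it is reversed); closest known reaction types are the NHC-catalysed intramolecular hydroacylation of aryl enol ethers to 2,2-disubstituted benzofuran-3-ones and the intermolecular asymmetric NHC hydroacylation of styrenes and cyclopropenes; the homobenzoin of 4 is reversible, the internal conjugated propenyl group is far less reactive than the terminal vinyl ether, and only 15 mol% of weak base is present, so the α-aryloxy ketone (pKa about 21 in DMSO) should not racemise.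

**Compound list**
1 | 4-allyl-2,6-dimethoxyphenol (methoxyeugenol) | C=CCc1cc(OC)c(O)c(OC)c1 | starting material
2 | (E)-2,6-dimethoxy-4-(prop-1-en-1-yl)phenol | C/C=C/c1cc(OC)c(O)c(OC)c1 | intermediate
3 | (E)-1,3-dimethoxy-5-(prop-1-en-1-yl)-2-(vinyloxy)benzene | C/C=C/c1cc(OC)c(OC=C)c(OC)c1 | intermediate
4 | 3,4,5-trimethoxybenzaldehyde | COc1cc(C=O)cc(OC)c1OC | starting material
5 | Breslow enaminol, catalyst-bound acyl anion equivalent: [(5S)-5-benzyl-2-mesityl-2,5,6,7-tetrahydro-3H-pyrrolo[2,1-c][1,2,4]triazol-3-ylidene](3,4,5-trimethoxyphenyl)methanol | Cc1cc(C)c(N2N=C3CC[C@@H](Cc4ccccc4)N3C2=C(O)c2cc(OC)c(OC)c(OC)c2)c(C)c1 | intermediate (not isolated)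
6 | (S,E)-2-[2,6-dimethoxy-4-(prop-1-en-1-yl)phenoxy]-1-(3,4,5-trimethoxyphenyl)propan-1-one | C/C=C/c1cc(OC)c(O[C@@H](C)C(=O)c2cc(OC)c(OC)c(OC)c2)c(OC)c1 | target

**Totals**
Total step count: 3. Longest linear sequence: 3 steps (1 → 2 → 3 → 6); aldehyde 4 enters in step 3.

**Steps most likely to fail, with fallbacks**

Most likely to fail is step 3. Intermolecular hydroacylation of an aryl vinyl ether is untested, so it may stall at the benzoin of 4, give low ee or the wrong sense of induction, or lose ee to the base. The fallback sets out from 4 and comes back at 6. Aldehyde 4 and acetaldehyde are joined by the thiamine-diphosphate enzyme benzaldehyde lyase (ThDP, MgSO4, phosphate buffer pH 8 with 20% DMSO, 30 °C), again with the aldehyde carbon of 4 as the acyl anion partner, to give (R)-2-hydroxy-1-(3,4,5-trimethoxyphenyl)propan-1-one F1. Mitsunobu etherification of F1 with phenol 2 (PPh3, DIAD, toluene, 0 °C to rt) inverts the carbinol centre and gives 6 as the S enantiomer. Material from this path also serves as the reference for absolute configuration and ee of the step 3 product.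

Second is step 2. The 2,6-dimethoxy-flanked phenol may react slowly or be O-acetylated instead of vinylated. The fallback sets out from 2 and comes back at 3. Phenol 2 is alkylated with excess 1,2-dibromoethane (K2CO3, acetone, reflux) to (E)-2-(2-bromoethoxy)-1,3-dimethoxy-5-(prop-1-en-1-yl)benzene F2. E2 elimination of F2 with KOtBu in THF (0 °C to rt) then gives vinyl ether 3.

Third is step 1. The free phenol may slow the Ru–H catalyst, or a Z fraction may be hard to remove at the phenol stage. The fallback sets out from 1 and comes back at 3, changing the order of events. Phenol 1 is vinylated first under the step 2 conditions to 5-allyl-1,3-dimethoxy-2-(vinyloxy)benzene F3. With no acidic OH left, F3 is isomerised through the benzylic/allylic carbanion with KOtBu (0.3 equiv) in DMSO at rt, which is thermodynamically E-selective and leaves the base-stable vinyl ether untouched, giving 3.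

**Further compounds**
F1 | step 3 | (R)-2-hydroxy-1-(3,4,5-trimethoxyphenyl)propan-1-one | C[C@@H](O)C(=O)c1cc(OC)c(OC)c(OC)c1
F2 | step 2 | (E)-2-(2-bromoethoxy)-1,3-dimethoxy-5-(prop-1-en-1-yl)benzene | C/C=C/c1cc(OC)c(OCCBr)c(OC)c1
F3 | step 1 | 5-allyl-1,3-dimethoxy-2-(vinyloxy)benzene | C=CCc1cc(OC)c(OC=C)c(OC)c1
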